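**Retrosynthetic overview**

The target is labda-8(17),13E-diene-7α,15,19-triol 19-acetate. The plan rests on ring B, whose only ring oxygen sits on C7 with C10 para and C5 meta to it, so ring B can be carried as the anisole ring of 7-methoxy-1-tetralone; and on C19, whose hydroxyl on C4 lies homoallylic to the Birch-derived C5=C10 alkene on the β face that C20 must occupy.
Late disconnections: C19 acetate; C13–C16 and C14–C15 (carboalumination of a C13 alkyne with formaldehyde trap); C12–C13 (acetylide alkylation); the 8(17)-en-7α-ol from a 7α,8α-epoxide; C9–C11 by Johnson–Claisen rearrangement from a 7β-allylic alcohol; C8–C17 by enone α′-methylation.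
Early disconnections: C10–C20 and C5–C20 are made together as a cyclopropane by C19-hydroxyl-directed zinc-carbenoid addition to the 5(10)-en-7-one, and acid then releases C20 as the angular methyl; the C4 quaternary centre comes from asymmetric hydrovinylation of the methylenetetralin.
Ring order: rings A and B both arrive with the tetralone (B aromatic, dearomatised by Birch reduction); the only ring closed is the cyclopropane C5–C10–C20 (step 6), which is opened again in step 7.

Key step: step 6

Numbering: labdane numbering is used for all bicyclic compounds (C18 = 4α-methyl, C19 = 4β-CH2O, C20 on C10, C17 on C8, side chain C11–C16); α is the face opposite C20.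
Assumption: the sense of induction in step 2 is fixed by the choice of ligand enantiomer, and the one that leads to (R)-6 is meant.
Remark: C8 in 20 and 21 is drawn as the expected 8α-methyl epimer; the C8 epimer would serve equally, since this centre becomes planar in step 11.

**Route**

Step 1
Reactants: 1 7-methoxy-1-tetralone; 2 methyltriphenylphosphonium bromide
Product: 4 7-methoxy-1-methylene-1,2,3,4-tetrahydronaphthalene, via methylenetriphenylphosphorane 3 (not isolated)
Conditions: 2, KOtBu, THF, 0 °C → rt; then 1, rt → 50 °C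
Reagents that add atoms: methyltriphenylphosphonium bromide, C[P+](c1ccccc1)(c1ccccc1)c1ccccc1.[Br-]
Why: Wittig methylenation of the aryl ketone with the non-stabilised ylide is routine and gives the 1,1-disubstituted styrene needed next; no stereocentre is formed.

Step 2
Reactants: 4 7-methoxy-1-methylene-1,2,3,4-tetrahydronaphthalene; 5 ethylene
Product: 6 (R)-7-methoxy-1-methyl-1-vinyl-1,2,3,4-tetrahydronaphthalene
Conditions: [(η3-C3H5)NiBr]2 (cat.), Na[B(3,5-(CF3)2C6H3)4], 1,1'-binaphthyl-2,2'-diyl phosphoramidite of bis(1-phenylethyl)amine (enantiomer leading to (R)-6), C2H4 (1 atm), CH2Cl2, −70 → −20 °C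
Reagents that add atoms: ethylene, C=C
Why: Nickel-hydride-catalysed asymmetric hydrovinylation of 1-methylenetetralins (hydride addition to the tertiary benzylic nickel species, ethylene insertion, β-hydride elimination) is an established route to benzylic all-carbon quaternary centres, and the chiral phosphoramidite on nickel selects the alkene face and so sets C4.

Step 3
Reactants: 6 (R)-7-methoxy-1-methyl-1-vinyl-1,2,3,4-tetrahydronaphthalene; 7 ozone
Product: 9 (S)-(7-methoxy-1-methyl-1,2,3,4-tetrahydronaphthalen-1-yl)methanol, via aldehyde 8 (not isolated)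
Conditions: O3, CH2Cl2/MeOH, −78 °C (stopped at first excess); Me2S, −78 °C → rt; then NaBH4, 0 °C
Reagents that add atoms: ozone, [O-][O+]=O
Why: Ozonolysis of the monosubstituted alkene is far faster than attack on the anisole ring, and borohydride reduction of the non-enolisable aldehyde gives the neopentyl C19 alcohol with the quaternary centre untouched.

Step 4
Reactants: 9 (S)-(7-methoxy-1-methyl-1,2,3,4-tetrahydronaphthalen-1-yl)methanol
Product: 10 [(1S)-7-methoxy-1-methyl-1,2,3,4,5,8-hexahydronaphthalen-1-yl]methanol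
Conditions: Li, NH3(l), THF, t-BuOH, −78 → −33 °C; NH4Cl
Reagents that add atoms: none
Why: Birch reduction of the anisole protonates ortho and meta to the methoxy group, leaving the C7=C8 enol ether and the tetrasubstituted C5=C10 alkene, as in the reduction of estradiol methyl ether.

Step 5
Reactants: 10 [(1S)-7-methoxy-1-methyl-1,2,3,4,5,8-hexahydronaphthalen-1-yl]methanol; 11 water
Product: 12 (S)-8-(hydroxymethyl)-8-methyl-3,4,5,6,7,8-hexahydronaphthalen-2(1H)-one (19-hydroxy 5(10)-en-7-one)
Conditions: (CO2H)2, MeOH/H2O, rt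
Reagents that add atoms: water, O
Why: Mild enol ether hydrolysis with oxalic acid frees the C7 ketone without moving the C5=C10 alkene into conjugation, giving the β,γ-unsaturated ketone.

Step 6
Reactants: 12 (S)-8-(hydroxymethyl)-8-methyl-3,4,5,6,7,8-hexahydronaphthalen-2(1H)-one; 13 diiodomethane
Product: 15 19-hydroxy-5β,20-cyclo-11,12,13,14,15,16,17-heptanorlabdan-7-one (5β,10β-methano 7-ketone), via (iodomethyl)zinc alkoxide 14 (not isolated)
Conditions: Et2Zn (3 equiv), CH2I2 (6 equiv), CH2Cl2, −10 °C → rt; aq NH4Cl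
Reagents that add atoms: diiodomethane, ICI
Why: Hydroxyl-directed Simmons–Smith cyclopropanation in its Furukawa form: Et2Zn converts the C19 hydroxyl into an ethylzinc alkoxide, exchange with CH2I2 places the iodomethylzinc carbenoid on that oxygen, and methylene is transferred to the C5=C10 alkene in one concerted butterfly-type step. The closest known reaction is the homoallylic-hydroxyl-directed methylenation of Birch-derived 5(10)-enes in the 19-norsteroid series. Only the three-membered ring C5–C10–C20 closes, by concerted [2+1] addition across the tetrasubstituted alkene, so C5–C20 and C10–C20 form together. The two new stereocentres C5 and C10 follow from the face of addition, which the C4 stereocentre controls: the zinc-bound C19 oxygen can reach only the face on which it stands, so C20 ends β and cis to C19. The step needs π-facial selectivity and chemoselectivity for the alkene over the β,γ-unsaturated ketone; the alkoxide tether secures the first, and the electron-rich alkene, the inertness of ketones to zinc carbenoids and the low temperature (which disfavours Lewis-acid-promoted double-bond migration) secure the second.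

Step 7
Reactants: 15 19-hydroxy-5β,20-cyclo-11,12,13,14,15,16,17-heptanorlabdan-7-one
Product: 16 19-hydroxy-11,12,13,14,15,16,17-heptanorlabd-5-en-7-one (10β-methyl Δ5-7-one)
Conditions: conc. HCl, MeOH, reflux
Reagents that add atoms: none
Why: Acid-catalysed homoconjugate opening of the β,γ-cyclopropyl ketone: the C6=C7 enol pushes into the C5–C20 bond while C20 is protonated, leaving C20 as the C10 methyl and a conjugated C5=C6 enone, the known behaviour of 5β,19-cyclo-3-ketosteroids; the C10 configuration was fixed in step 6.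

Step 8
Reactants: 16 19-hydroxy-11,12,13,14,15,16,17-heptanorlabd-5-en-7-one; 17 tert-butyldimethylsilyl chloride
Product: 18 19-(tert-butyldimethylsilyloxy)-11,12,13,14,15,16,17-heptanorlabd-5-en-7-one
Conditions: TBSCl, imidazole, DMAP (cat.), DMF, rt → 40 °C
Reagents that add atoms: tert-butyldimethylsilyl chloride, CC(C)(C)[Si](C)(C)Cl
Why: Silylation of the primary neopentyl alcohol masks C19 for the basic, reducing and organometallic steps that follow.

Step 9
Reactants: 18 19-(tert-butyldimethylsilyloxy)-11,12,13,14,15,16,17-heptanorlabd-5-en-7-one; 19 iodomethane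
Product: 20 19-(tert-butyldimethylsilyloxy)-11,12,13,14,15,16-hexanorlabd-5-en-7-one (8α-methyl drawn)
Conditions: LiN(iPr)2, THF, −78 °C; MeI, −78 → −30 °C
Reagents that add atoms: iodomethane, CI
Why: Kinetic α′-deprotonation of the enone can occur only at C8 (C4 and C10 are quaternary, so there is no γ-hydrogen), and alkylation of the cross-conjugated dienolate brings in C17, expected anti to the C10 methyl although the C8 configuration is not retained later.

Step 10
Reactants: 20 19-(tert-butyldimethylsilyloxy)-11,12,13,14,15,16-hexanorlabd-5-en-7-one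
Product: 21 19-(tert-butyldimethylsilyloxy)-11,12,13,14,15,16-hexanor-5α-labdan-7-one (8α-methyl drawn)
Conditions: Li, NH3(l), THF, t-BuOH (1 equiv), −78 °C; NH4Cl
Reagents that add atoms: none
Why: Dissolving-metal reduction of the enone protonates the β-carbon C5 axially on the α face, anti to the C10 methyl, so the trans-decalin (H5 α) should form as with Δ4-3-ketosteroids and 4,4,10-trimethyl-Δ5-octalin-7-ones.

Step 11
Reactants: 21 19-(tert-butyldimethylsilyloxy)-11,12,13,14,15,16-hexanor-5α-labdan-7-one; 22 iodotrimethylsilane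
Product: 23 7-(trimethylsilyloxy)-19-(tert-butyldimethylsilyloxy)-11,12,13,14,15,16-hexanorlabd-7-ene
Conditions: TMSI, (Me3Si)2NH, CH2Cl2, −20 °C → rt
Reagents that add atoms: iodotrimethylsilane, C[Si](C)(C)I
Why: Enol silylation under equilibrating conditions gives the more substituted C7=C8 silyl enol ether, the direction also preferred by trans-fused ketones of this type and favoured further by the crowded C6 side.

Step 12
Reactants: 23 7-(trimethylsilyloxy)-19-(tert-butyldimethylsilyloxy)-11,12,13,14,15,16-hexanorlabd-7-ene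
Product: 24 19-(tert-butyldimethylsilyloxy)-11,12,13,14,15,16-hexanorlabd-8-en-7-one
Conditions: Pd(OAc)2 (1.1 equiv), MeCN, rt
Reagents that add atoms: none
Why: Saegusa–Ito oxidation: the palladium enolate bonded at C8 undergoes β-hydride elimination towards C9 and gives the conjugated endocyclic 8-methyl enone.

Step 13
Reactants: 24 19-(tert-butyldimethylsilyloxy)-11,12,13,14,15,16-hexanorlabd-8-en-7-one
Product: 25 19-(tert-butyldimethylsilyloxy)-11,12,13,14,15,16-hexanorlabd-8-en-7β-ol
Conditions: NaBH4, CeCl3·7H2O, MeOH, −40 → 0 °C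
Reagents that add atoms: none
Why: Luche 1,2-reduction, in which hydride adds to C7 axially from the α face (anti to the pseudo-axial C6–H and away from the β substituents on C4 and C10), so the alcohol should be 7β and pseudo-equatorial.

Step 14
Reactants: 25 19-(tert-butyldimethylsilyloxy)-11,12,13,14,15,16-hexanorlabd-8-en-7β-ol; 26 triethyl orthoacetate
Product: 28 ethyl 19-(tert-butyldimethylsilyloxy)-13,14,15,16-tetranorlabd-7-en-12-oate, via ketene acetal 27 (not isolated)
Conditions: MeC(OEt)3, EtCO2H (cat.), xylene, 140 °C, EtOH distilled off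
Reagents that add atoms: triethyl orthoacetate, CCOC(C)(OCC)OCC
Why: Johnson–Claisen rearrangement: the mixed ketene acetal on the 7β oxygen rearranges suprafacially, so C11 bonds to C9 on the β face (H9 α) while the alkene moves to C7=C8, the same syn delivery next to an angular methyl that Claisen rearrangements of steroidal Δ4-3β-ols show.

Step 15
Reactants: 28 ethyl 19-(tert-butyldimethylsilyloxy)-13,14,15,16-tetranorlabd-7-en-12-oate
Product: 29 19-(tert-butyldimethylsilyloxy)-13,14,15,16-tetranorlabd-7-en-12-ol
Conditions: LiAlH4, Et2O, 0 °C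
Reagents that add atoms: none
Why: Hydride reduction of the ester to the primary alcohol, with the silyl ether and the trisubstituted alkene inert.

Step 16
Reactants: 29 19-(tert-butyldimethylsilyloxy)-13,14,15,16-tetranorlabd-7-en-12-ol; 30 iodine
Product: 31 12-iodo-19-(tert-butyldimethylsilyloxy)-13,14,15,16-tetranorlabd-7-ene
Conditions: I2, PPh3, imidazole, CH2Cl2, 0 °C → rt
Reagents that add atoms: iodine, II
Why: Appel-type iodination converts the unhindered primary alcohol into the iodide under neutral conditions.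

Step 17
Reactants: 31 12-iodo-19-(tert-butyldimethylsilyloxy)-13,14,15,16-tetranorlabd-7-ene; 32 trimethylsilylacetylene
Product: 34 19-(tert-butyldimethylsilyloxy)-14-(trimethylsilyl)-15,16-dinorlabd-7-en-13-yne, via lithium (trimethylsilyl)acetylide 33 (not isolated)
Conditions: 32, n-BuLi, THF, −78 °C; then 31, DMPU, −78 °C → rt
Reagents that add atoms: trimethylsilylacetylene, C#C[Si](C)(C)C
Why: SN2 alkylation of the lithium acetylide by the primary iodide in a dipolar aprotic co-solvent adds C13 and C14, and the silyl cap keeps the alkyne inert in the next two steps.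

Step 18
Reactants: 34 19-(tert-butyldimethylsilyloxy)-14-(trimethylsilyl)-15,16-dinorlabd-7-en-13-yne; 35 3-chloroperbenzoic acid
Product: 36 7α,8α-epoxy-19-(tert-butyldimethylsilyloxy)-14-(trimethylsilyl)-15,16-dinorlabd-13-yne
Conditions: mCPBA, NaHCO3, CH2Cl2, 0 °C
Reagents that add atoms: 3-chloroperbenzoic acid, OOC(=O)c1cccc(Cl)c1
Why: Prilezhaev epoxidation of the trisubstituted Δ7 alkene from the α face, opposite the axial C10 methyl and the β side chain on C9, while the silylalkyne reacts far more slowly.

Step 19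
Reactants: 36 7α,8α-epoxy-19-(tert-butyldimethylsilyloxy)-14-(trimethylsilyl)-15,16-dinorlabd-13-yne
Product: 38 19-(tert-butyldimethylsilyloxy)-14-(trimethylsilyl)-15,16-dinorlabd-8(17)-en-13-yn-7α-ol, via diethylaluminium 2,2,6,6-tetramethylpiperidide 37 (not isolated)
Conditions: Et2AlCl, lithium 2,2,6,6-tetramethylpiperidide, toluene, 0 °C; then 36, 0 °C → rt; aq potassium sodium tartrate
Reagents that add atoms: none
Why: Aluminium-amide-mediated isomerisation of an epoxide to an allylic alcohol (syn β-elimination): aluminium binds the epoxide oxygen and the amide removes a proton from the C17 methyl, the group cis to H7, so the C8–O bond opens to the 8(17)-alkene while the C7–O bond keeps its α configuration.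

Step 20
Reactants: 38 19-(tert-butyldimethylsilyloxy)-14-(trimethylsilyl)-15,16-dinorlabd-8(17)-en-13-yn-7α-ol
Product: 39 19-(tert-butyldimethylsilyloxy)-15,16-dinorlabd-8(17)-en-13-yn-7α-ol
Conditions: K2CO3, MeOH, rt
Reagents that add atoms: none
Why: Base-catalysed methanolysis of the alkynyl C–Si bond frees the terminal alkyne, and the hindered neopentyl silyl ether is stable to these conditions.

Step 21
Reactants: 39 19-(tert-butyldimethylsilyloxy)-15,16-dinorlabd-8(17)-en-13-yn-7α-ol; 40 trimethylaluminium; 41 paraformaldehyde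
Product: 44 19-(tert-butyldimethylsilyloxy)labda-8(17),13E-diene-7α,15-diol, via alkenylalane 42 (not isolated), via lithium alanate 43 (not isolated)
Conditions: Me3Al (4 equiv), Cp2ZrCl2 (0.5 equiv), CH2Cl2, 0 °C → rt; then n-BuLi, THF, −78 °C; (CH2O)n, −78 °C → rt; aq potassium sodium tartrate
Reagents that add atoms: trimethylaluminium, C[Al](C)C; paraformaldehyde (as formaldehyde), C=O
Why: Negishi carboalumination catalysed by Cp2ZrCl2 adds methyl and aluminium syn across the terminal alkyne with methyl on C13, and the derived alkenyl alanate adds to formaldehyde with retention, so the C13=C14 alkene is E; the C7 hydroxyl travels as its aluminium alkoxide.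

Step 22
Reactants: 44 19-(tert-butyldimethylsilyloxy)labda-8(17),13E-diene-7α,15-diol; 45 2-methoxypropene
Product: 46 7α,15-bis(2-methoxyprop-2-yloxy)-19-(tert-butyldimethylsilyloxy)labda-8(17),13E-diene
Conditions: 2-methoxypropene (excess), PPTS (cat.), CH2Cl2, 0 °C; Et3N quench
Reagents that add atoms: 2-methoxypropene, COC(C)=C
Why: Acid-catalysed addition of both hydroxyls to the enol ether gives achiral mixed-ketal ethers that tolerate fluoride and acylation and come off under very mild acid.

Step 23
Reactants: 46 7α,15-bis(2-methoxyprop-2-yloxy)-19-(tert-butyldimethylsilyloxy)labda-8(17),13E-diene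
Product: 47 7α,15-bis(2-methoxyprop-2-yloxy)labda-8(17),13E-dien-19-ol
Conditions: Bu4NF, THF, rt → 45 °C
Reagents that add atoms: none
Why: Fluoride-mediated desilylation frees only the C19 hydroxyl, because the ketal ethers are inert to fluoride.

Step 24
Reactants: 47 7α,15-bis(2-methoxyprop-2-yloxy)labda-8(17),13E-dien-19-ol; 48 acetic anhydride
Product: 49 19-acetoxy-7α,15-bis(2-methoxyprop-2-yloxy)labda-8(17),13E-diene
Conditions: Ac2O, pyridine, DMAP (cat.), CH2Cl2, rt
Reagents that add atoms: acetic anhydride, CC(=O)OC(C)=O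
Why: DMAP-catalysed acylation of the single free primary hydroxyl places the acetate on C19 and nowhere else.

Step 25
Reactants: 49 19-acetoxy-7α,15-bis(2-methoxyprop-2-yloxy)labda-8(17),13E-diene
Product: 50 labda-8(17),13E-diene-7α,15,19-triol 19-acetate (CNP0209062.1)
Conditions: PPTS (cat.), MeOH, 0 °C → rt
Reagents that add atoms: none
Why: Mild acid-catalysed transketalisation to methanol removes both 2-methoxyprop-2-yl groups without cleaving the acetate or ionising the allylic alcohols.

**Compound list**

1 | 7-methoxy-1-tetralone | COc1ccc2CCCC(=O)c2c1 | starting material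
2 | methyltriphenylphosphonium bromide | C[P+](c1ccccc1)(c1ccccc1)c1ccccc1.[Br-] | starting material
3 | methylenetriphenylphosphorane | C=P(c1ccccc1)(c1ccccc1)c1ccccc1 | intermediate
4 | 7-methoxy-1-methylene-1,2,3,4-tetrahydronaphthalene | COc1ccc2CCCC(=C)c2c1 | intermediate
5 | ethylene | C=C | starting material
6 | (R)-7-methoxy-1-methyl-1-vinyl-1,2,3,4-tetrahydronaphthalene | COc1ccc2CCC[C@](C)(C=C)c2c1 | intermediate
7 | ozone | [O-][O+]=O | starting material
8 | (S)-7-methoxy-1-methyl-1,2,3,4-tetrahydronaphthalene-1-carbaldehyde | COc1ccc2CCC[C@](C)(C=O)c2c1 | intermediate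
9 | (S)-(7-methoxy-1-methyl-1,2,3,4-tetrahydronaphthalen-1-yl)methanol | COc1ccc2CCC[C@](C)(CO)c2c1 | intermediate
10 | [(1S)-7-methoxy-1-methyl-1,2,3,4,5,8-hexahydronaphthalen-1-yl]methanol (C7=C8 enol ether, C5=C10 alkene) | COC1=CCC2=C(C1)[C@@](C)(CO)CCC2 | intermediate
11 | water | O | starting material
12 | (S)-8-(hydroxymethyl)-8-methyl-3,4,5,6,7,8-hexahydronaphthalen-2(1H)-one (19-hydroxy 5(10)-en-7-one) | O=C1CCC2=C(C1)[C@@](C)(CO)CCC2 | intermediate
13 | diiodomethane | ICI | starting material
14 | (iodomethyl)zinc alkoxide of 12 | O=C1CCC2=C(C1)[C@@](C)(CO[Zn]CI)CCC2 | intermediate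
15 | 19-hydroxy-5β,20-cyclo-11,12,13,14,15,16,17-heptanorlabdan-7-one (C20 bridges C5 and C10 on the β face, cis to C19) | O=C1CC[C@]23C[C@@]2(C1)[C@@](C)(CO)CCC3 | intermediate
16 | 19-hydroxy-11,12,13,14,15,16,17-heptanorlabd-5-en-7-one (10β-methyl) | O=C1C=C2[C@@](C)(CO)CCC[C@]2(C)CC1 | intermediate
17 | tert-butyldimethylsilyl chloride | CC(C)(C)[Si](C)(C)Cl | starting material
18 | 19-(tert-butyldimethylsilyloxy)-11,12,13,14,15,16,17-heptanorlabd-5-en-7-one | O=C1C=C2[C@@](C)(CO[Si](C)(C)C(C)(C)C)CCC[C@]2(C)CC1 | intermediate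
19 | iodomethane | CI | starting material
20 | 19-(tert-butyldimethylsilyloxy)-11,12,13,14,15,16-hexanorlabd-5-en-7-one (8α-methyl drawn) | O=C1C=C2[C@@](C)(CO[Si](C)(C)C(C)(C)C)CCC[C@]2(C)C[C@@H]1C | intermediate
21 | 19-(tert-butyldimethylsilyloxy)-11,12,13,14,15,16-hexanor-5α-labdan-7-one (8α-methyl drawn) | O=C1C[C@H]2[C@@](C)(CO[Si](C)(C)C(C)(C)C)CCC[C@]2(C)C[C@@H]1C | intermediate
22 | iodotrimethylsilane | C[Si](C)(C)I | starting material
23 | 7-(trimethylsilyloxy)-19-(tert-butyldimethylsilyloxy)-11,12,13,14,15,16-hexanorlabd-7-ene | CC1=C(O[Si](C)(C)C)C[C@H]2[C@@](C)(CO[Si](C)(C)C(C)(C)C)CCC[C@]2(C)C1 | intermediate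
24 | 19-(tert-butyldimethylsilyloxy)-11,12,13,14,15,16-hexanorlabd-8-en-7-one | O=C1C[C@H]2[C@@](C)(CO[Si](C)(C)C(C)(C)C)CCC[C@]2(C)C=C1C | intermediate
25 | 19-(tert-butyldimethylsilyloxy)-11,12,13,14,15,16-hexanorlabd-8-en-7β-ol | O[C@H]1C[C@H]2[C@@](C)(CO[Si](C)(C)C(C)(C)C)CCC[C@]2(C)C=C1C | intermediate
26 | triethyl orthoacetate | CCOC(C)(OCC)OCC | starting material
27 | 7β-(1-ethoxyvinyloxy) ketene acetal of 25 | C=C(OCC)O[C@H]1C[C@H]2[C@@](C)(CO[Si](C)(C)C(C)(C)C)CCC[C@]2(C)C=C1C | intermediate
28 | ethyl 19-(tert-butyldimethylsilyloxy)-13,14,15,16-tetranorlabd-7-en-12-oate (H9 α) | CC1=CC[C@H]2[C@@](C)(CO[Si](C)(C)C(C)(C)C)CCC[C@]2(C)[C@H]1CC(=O)OCC | intermediate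
29 | 19-(tert-butyldimethylsilyloxy)-13,14,15,16-tetranorlabd-7-en-12-ol | CC1=CC[C@H]2[C@@](C)(CO[Si](C)(C)C(C)(C)C)CCC[C@]2(C)[C@H]1CCO | intermediate
30 | iodine | II | starting material
31 | 12-iodo-19-(tert-butyldimethylsilyloxy)-13,14,15,16-tetranorlabd-7-ene | CC1=CC[C@H]2[C@@](C)(CO[Si](C)(C)C(C)(C)C)CCC[C@]2(C)[C@H]1CCI | intermediate
32 | trimethylsilylacetylene | C#C[Si](C)(C)C | starting material
33 | lithium (trimethylsilyl)acetylide | [Li]C#C[Si](C)(C)C | intermediate
34 | 19-(tert-butyldimethylsilyloxy)-14-(trimethylsilyl)-15,16-dinorlabd-7-en-13-yne | CC1=CC[C@H]2[C@@](C)(CO[Si](C)(C)C(C)(C)C)CCC[C@]2(C)[C@H]1CCC#C[Si](C)(C)C | intermediate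
35 | 3-chloroperbenzoic acid | OOC(=O)c1cccc(Cl)c1 | starting material
36 | 7α,8α-epoxy-19-(tert-butyldimethylsilyloxy)-14-(trimethylsilyl)-15,16-dinorlabd-13-yne | C[C@@]12O[C@@H]1C[C@H]3[C@@](C)(CO[Si](C)(C)C(C)(C)C)CCC[C@]3(C)[C@H]2CCC#C[Si](C)(C)C | intermediate
37 | diethylaluminium 2,2,6,6-tetramethylpiperidide | CC[Al](CC)N1C(C)(C)CCCC1(C)C | intermediate
38 | 19-(tert-butyldimethylsilyloxy)-14-(trimethylsilyl)-15,16-dinorlabd-8(17)-en-13-yn-7α-ol | C=C1[C@H](O)C[C@H]2[C@@](C)(CO[Si](C)(C)C(C)(C)C)CCC[C@]2(C)[C@H]1CCC#C[Si](C)(C)C | intermediate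
39 | 19-(tert-butyldimethylsilyloxy)-15,16-dinorlabd-8(17)-en-13-yn-7α-ol | C=C1[C@H](O)C[C@H]2[C@@](C)(CO[Si](C)(C)C(C)(C)C)CCC[C@]2(C)[C@H]1CCC#C | intermediate
40 | trimethylaluminium | C[Al](C)C | starting material
41 | paraformaldehyde (source of formaldehyde) | C=O | starting material
42 | (13E)-14-(dimethylalumino)alkene, 7-O-dimethylaluminium alkoxide (alkenylalane) | C=C1[C@H](O[Al](C)C)C[C@H]2[C@@](C)(CO[Si](C)(C)C(C)(C)C)CCC[C@]2(C)[C@H]1CC/C(C)=C/[Al](C)C | intermediate
43 | lithium butyl(dimethyl)alkenylalanate of 42 | [Li+].C=C1[C@H](O[Al](C)C)C[C@H]2[C@@](C)(CO[Si](C)(C)C(C)(C)C)CCC[C@]2(C)[C@H]1CC/C(C)=C/[Al-](C)(C)CCCC | intermediate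
44 | 19-(tert-butyldimethylsilyloxy)labda-8(17),13E-diene-7α,15-diol | C=C1[C@H](O)C[C@H]2[C@@](C)(CO[Si](C)(C)C(C)(C)C)CCC[C@]2(C)[C@H]1CC/C(C)=C/CO | intermediate
45 | 2-methoxypropene | COC(C)=C | starting material
46 | 7α,15-bis(2-methoxyprop-2-yloxy)-19-(tert-butyldimethylsilyloxy)labda-8(17),13E-diene | C=C1[C@H](OC(C)(C)OC)C[C@H]2[C@@](C)(CO[Si](C)(C)C(C)(C)C)CCC[C@]2(C)[C@H]1CC/C(C)=C/COC(C)(C)OC | intermediate
47 | 7α,15-bis(2-methoxyprop-2-yloxy)labda-8(17),13E-dien-19-ol | C=C1[C@H](OC(C)(C)OC)C[C@H]2[C@@](C)(CO)CCC[C@]2(C)[C@H]1CC/C(C)=C/COC(C)(C)OC | intermediate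
48 | acetic anhydride | CC(=O)OC(C)=O | starting material
49 | 19-acetoxy-7α,15-bis(2-methoxyprop-2-yloxy)labda-8(17),13E-diene | C=C1[C@H](OC(C)(C)OC)C[C@H]2[C@@](C)(COC(C)=O)CCC[C@]2(C)[C@H]1CC/C(C)=C/COC(C)(C)OC | intermediate
50 | labda-8(17),13E-diene-7α,15,19-triol 19-acetate (CNP0209062.1) | C=C1[C@H](O)C[C@H]2[C@@](C)(COC(C)=O)CCC[C@]2(C)[C@H]1CC/C(C)=C/CO | target

**Step count**

Total: 25 steps. Longest linear sequence: 25 steps (fully linear from 1).

**Steps most likely to fail**

1. Step 6. The C5=C10 alkene may migrate into conjugation with the free C7 ketone under the Lewis-acidic zinc iodide before the hindered tetrasubstituted alkene is methylenated, and facial control may erode if undirected carbenoid competes. The fallback sets out from 10 and never frees the ketone: ethylene glycol with pyridinium p-toluenesulfonate in CH2Cl2 should exchange the enol ether for the dioxolane, giving the 7,7-ethylenedioxy 5(10)-ene alcohol F1. The same C19-directed Et2Zn/CH2I2 methylenation on this non-enolisable substrate should give the 5β,20-cyclo ketal F2. Aqueous HCl in MeOH at reflux should then remove the ketal and open the cyclopropane in one operation, returning to the route at 16.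

2. Step 14. The rearrangement must pass through a boat-like ring B with C11 arriving beside the axial C10 methyl, so it may be slower than acid-promoted ionisation and dehydration of the allylic alcohol to a diene. The fallback sets out from 25 and uses a [2,3]-Wittig–Still rearrangement, whose five-membered envelope needs no boat. KH and Bu3SnCH2I in THF should give the 7β-(tributylstannylmethyl) ether F3. n-BuLi in THF (−78 → 0 °C) should effect tin–lithium exchange and the suprafacial [2,3] shift to the 9β-hydroxymethyl Δ7-alkene F4. Tf2O with 2,6-lutidine at −78 °C should give the primary triflate F5. Displacement with 3-lithio-1-(trimethylsilyl)propyne (from 1-(trimethylsilyl)propyne and n-BuLi) in THF at −78 °C supplies C12 to C14 and returns to the route at 34.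

3. Step 12. β-Hydride elimination may go towards the C17 methyl (exocyclic enone), palladation of the tetrasubstituted enol ether may be sluggish, and regiochemical leakage in the enol silylation of step 11 would compound this.

**Further compounds**

F1 | step 6 | 7,7-ethylenedioxy 5(10)-ene alcohol (dioxolane of 12) | C1COC2(O1)CCC3=C(C2)[C@@](C)(CO)CCC3
F2 | step 6 | 5β,20-cyclo ketal (dioxolane of 15) | C1COC2(O1)CC[C@]34C[C@@]3(C2)[C@@](C)(CO)CCC4
F3 | step 14 | 7β-(tributylstannylmethyl) ether of 25 | CCCC[Sn](CCCC)(CCCC)CO[C@H]1C[C@H]2[C@@](C)(CO[Si](C)(C)C(C)(C)C)CCC[C@]2(C)C=C1C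
F4 | step 14 | 9β-hydroxymethyl Δ7-alkene (19-silyloxy-12,13,14,15,16-pentanorlabd-7-en-11-ol) | CC1=CC[C@H]2[C@@](C)(CO[Si](C)(C)C(C)(C)C)CCC[C@]2(C)[C@H]1CO
F5 | step 14 | trifluoromethanesulfonate of F4 | CC1=CC[C@H]2[C@@](C)(CO[Si](C)(C)C(C)(C)C)CCC[C@]2(C)[C@H]1COS(=O)(=O)C(F)(F)F
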